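The data are simulated with made-up constants; noise was put on by code.

At 0.250 d the violet run already held 23.6% of target, and by 2.50 d it was falling, so I read each run as two rates: a climb and a fall.

| setting | violet | blue | teal | flask |
|---|---|---|---|---|
| substrate | 0.71 M | 0.71 M | 0.35 M | 0.71 M |
| partner | 0.426 M | 0.426 M | 0.426 M | 0.426 M |
| catalyst | 25 mM | 40 mM | 18 mM | 18 mM |
| remark | run made earlier | run made earlier | run made earlier |  |
| time |  |  |  | 15 d |

| run | time / d | target / % |
|---|---|---|
| violet | 0.250 | 23.6 |
| violet | 0.833 | 33.0 |
| violet | 2.50 | 27.3 |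
| violet | 6.00 | 19.0 |
| violet | 20.0 | 12.1 |
| blue | 0.250 | 30.0 |
| blue | 0.833 | 33.3 |
| blue | 2.50 | 27.1 |
| blue | 6.00 | 21.0 |
| blue | 20.0 | 9.7 |
| teal | 0.250 | 22.4 |
| teal | 0.833 | 38.7 |
| teal | 2.50 | 37.1 |
| teal | 6.00 | 33.5 |
| teal | 20.0 | 20.2 |

(each reading ± 1 percentage point)

- in percentages every species weighs as the substrate in it: one self-condensation product counts as two
- steps under discussion: substrate + partner + catalyst <-> target + catalyst; 2 substrate -> self-condensation product

- time, not beyond 15 d, at which the flask holds most target
- the amount of target, in percent of the substrate charged, at that time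

Violet's fall from 0.833 d to 2.50 d gave a first-order rate λ of 0.114 d⁻¹. Run back to the start, that line stood at A, 36.3%. I pictured the target as this line minus a gap closing at the climb rate r, treated as pseudo-first-order. The first violet reading then gave r as 4.43 d⁻¹. Scaled by catalyst, the flask's r was 3.19 d⁻¹.

The rule I carried was the climb-to-fall ratio, g = r/λ, here 28.0. In that picture the best time is ln g divided by r minus λ, which put the flask at 1.08 d, with 30.9% of target.

The weak link was carrying λ down to the flask's catalyst. Blue's fall, 0.124 d⁻¹, moved the time to 1.06 d, so I kept my numbers.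

The forecast said 1.1 d (0.8 d to 1.5 d) and 31.5% (29% to 33.5%), a height above mine, noting that “The late decline looks similar across catalyst loadings”.

The flask gave 29.7% at 1.15 d.

    substrate + partner + catalyst ⇌ target + catalyst, rate k1*[substrate]*[partner]*[catalyst] forward; the back reaction follows from the equilibrium constant (K = 4.60 L mol⁻¹, k = 7.30 L² mol⁻² h⁻¹)
    2 substrate → self-condensation product (k = 0.0390 L mol⁻¹ h⁻¹)

The flask held 29.4% of target at 0.923 d and 28.8% at 1.73 d. Teal holds half the flask's substrate at the same catalyst, and its fall from 2.50 d to 6.00 d is 0.0292 d⁻¹. That raises g to 109 and the reckoned best time to 1.49 d. The flask charged with half the substrate reached its best at 1.53 d.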